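A direct plan would cut the depside at its ester C–O bond: each ring would be made on its own by malonate–enone annulation and dehydrogenation, and 2,4-dimethoxy-6-propylbenzoic acid A1 would acylate the 4-OH of benzyl 2,4-dihydroxy-6-pentylbenzoate A2 to give benzyl 4-[(2,4-dimethoxy-6-propylbenzoyl)oxy]-2-hydroxy-6-pentylbenzoate A3, which would be hydrogenolysed.
Its weakest steps would be:
- the aromatisation of each cyclohexenone ester by halogenation and dehydrohalogenation, needed twice, in which halogenation of the new resorcinol ring would compete;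
- the change of the ester group of the pentyl ring to a hydrogenolysable one, about four operations through a decarboxylation-prone free acid that would add no complexity;
- the acylation by the di-ortho-substituted acid A1, slow at the hindered carbonyl and dependent on discrimination between the two phenols of A2.

The route would rest instead on a benzannulation: ring A (the 2,4-dimethoxy-6-propylbenzoyl ring, C1'–C6') would not be attached as a finished acid but grown on the ester oxygen. Its C1' and C6' map onto the triple bond of a hex-2-ynoate, its C2'–C5' onto 1,3-dimethoxycyclohexa-1,3-diene. Unhindered hex-2-ynoic acid would acylate the 4-OH of 2,4-dihydroxy-6-pentylbenzaldehyde; one Alder–Rickert reaction (Diels–Alder addition, then loss of ethylene) would then form C1'–C2' and C6'–C5' and deliver both methoxy groups, the propyl group and the di-ortho-substituted aryl ester together. No hindered acid would be coupled, no ring aromatised by halogenation, and the formyl group, a latent carboxyl, would make ester protecting groups unnecessary.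

Key step: step 4

Remark on the chemistry: the target is achiral, so no stereocentre has to be set. Ring A is the 2,4-dimethoxy-6-propylbenzoyl ring (C1'–C6') and ring B the salicylic acid ring (C1–C6).

**Step 1**
Reactants: 1 1,5-dimethoxycyclohexa-1,4-diene
Product: 2 1,3-dimethoxycyclohexa-1,3-diene
Conditions: KOt-Bu (0.2 equiv), DMSO, rt, N2; H2O, pentane extraction; distillation at reduced pressure
Reagents that add atoms: none
Why: Base-mediated prototropic isomerisation of the 1,4-diene through its pentadienyl anion should move one double bond into conjugation and give a mixture enriched in the conjugated bis-enol ether, the only isomer that can serve as the diene in step 4.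

**Step 2**
Reactants: 3 olivetol (5-pentylbenzene-1,3-diol)
Product: 5 2,4-dihydroxy-6-pentylbenzaldehyde, via iminium chloride 4 (not isolated)
Conditions: POCl3 (1.5 equiv), DMF, 0 °C to rt, 3 h; then ice–H2O, 50 °C, 1 h
Reagents that add atoms: N,N-dimethylformamide, CN(C)C=O; water, O
Why: In this Vilsmeier–Haack formylation the chloroiminium ion should attack C4 of the resorcinol (ortho to one hydroxyl, para to the other) rather than the more crowded C2 between the two hydroxyls, and hydrolysis of iminium salt 4 should free the aldehyde.

**Step 3**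
Reactants: 5 2,4-dihydroxy-6-pentylbenzaldehyde; 6 hex-2-ynoic acid
Product: 8 4-formyl-3-hydroxy-5-pentylphenyl hex-2-ynoate, via O-acylisourea 7 (not isolated)
Conditions: DCC (1.1 equiv), DMAP (0.05 equiv), CH2Cl2, 0 °C, 3 h
Reagents that add atoms: none
Why: In this Steglich esterification the non-chelated and more acidic 4-OH (para to the formyl group) should be acylated while the 2-OH stays hydrogen-bonded to the aldehyde carbonyl, and the low temperature and small amount of DMAP should limit isomerisation of the alk-2-ynoate to the allenoate.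

**Step 4**
Reactants: 8 4-formyl-3-hydroxy-5-pentylphenyl hex-2-ynoate; 2 1,3-dimethoxycyclohexa-1,3-diene
Product: 12 4-formyl-3-hydroxy-5-pentylphenyl 2,4-dimethoxy-6-propylbenzoate, via trimethylsilyl ether 9 (not isolated), via bicyclooctadiene adduct 10 (not isolated), via silylated depside aldehyde 11 (not isolated)
Conditions: N,O-bis(trimethylsilyl)acetamide (1.5 equiv), toluene, 60 °C, 1 h, volatiles removed in vacuo; then 2 (4 equiv), BHT (cat.), sealed tube, 150 °C, then 190 °C; then 1 M HCl, THF, rt
Reagents that add atoms: none
Why: Transient O-silylation removes the acidic phenolic proton, and the electron-rich diene 2 then adds across the electron-poor triple bond of the aryl alk-2-ynoate in an intermolecular normal-demand Diels–Alder reaction to give bicyclo[2.2.2]octadiene 10, which on further heating expels its CH2–CH2 bridge as ethylene by retro-Diels–Alder reaction. This is the Alder–Rickert reaction, a known benzannulation of alk-2-ynoate esters with 1,3-dimethoxycyclohexa-1,3-diene. Ring A is closed by an intermolecular [4+2] cycloaddition that forms the C1'–C2' and C6'–C5' bonds, and it is aromatised by [4+2] cycloreversion without an oxidant. No stereocentre has to be controlled, since the two bridgehead centres of racemic 10 vanish on loss of ethylene. The step needs regioselectivity, which the substrate pair secures: both methoxy groups place the largest HOMO coefficient on the unsubstituted diene terminus C4, which bonds to the propyl-bearing β-carbon of the ynoate, so that the C1 methoxy group ends ortho and the C3 methoxy group para to the ester carbonyl, with propyl at the other ortho position. It also needs the alkyne to react in preference to the formyl group, which is secured because that group is flanked by two ortho substituents, is no longer hydrogen-bond-activated after silylation and would add alkoxydienes only under Lewis acid catalysis, while dilute acid at the end cleaves the silyl ether.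

**Step 5**
Reactants: 12 4-formyl-3-hydroxy-5-pentylphenyl 2,4-dimethoxy-6-propylbenzoate
Product: 13 4-[(2,4-dimethoxy-6-propylbenzoyl)oxy]-2-hydroxy-6-pentylbenzoic acid (target)
Conditions: NaClO2 (1.5 equiv), H2NSO3H (3 equiv), THF–H2O, 0 °C, 1 h; extraction and crystallisation below 30 °C
Reagents that add atoms: sodium chlorite, [Na+].[O-]Cl=O
Why: This Lindgren–Pinnick chlorite oxidation should convert the aldehyde into the acid under weakly acidic conditions that leave the hindered aryl ester and the methyl ethers untouched, with sulfamic acid consuming the hypochlorous acid before it can chlorinate either electron-rich ring.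

## Compound list
1 | 1,5-dimethoxycyclohexa-1,4-diene | COC1=CCC=C(OC)C1 | starting material
2 | 1,3-dimethoxycyclohexa-1,3-diene | COC1=CC(OC)=CCC1 | intermediate
3 | olivetol (5-pentylbenzene-1,3-diol) | CCCCCc1cc(O)cc(O)c1 | starting material
4 | (2,4-dihydroxy-6-pentylbenzylidene)dimethyliminium chloride (not isolated) | CCCCCc1cc(O)cc(O)c1C=[N+](C)C.[Cl-] | intermediate
5 | 2,4-dihydroxy-6-pentylbenzaldehyde | CCCCCc1cc(O)cc(O)c1C=O | intermediate
6 | hex-2-ynoic acid | CCCC#CC(=O)O | starting material
7 | N,N'-dicyclohexyl-O-(hex-2-ynoyl)isourea (not isolated) | CCCC#CC(=O)OC(=NC1CCCCC1)NC1CCCCC1 | intermediate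
8 | 4-formyl-3-hydroxy-5-pentylphenyl hex-2-ynoate | CCCCCc1cc(OC(=O)C#CCCC)cc(O)c1C=O | intermediate
9 | 4-formyl-5-pentyl-3-(trimethylsilyloxy)phenyl hex-2-ynoate (not isolated) | CCCCCc1cc(OC(=O)C#CCCC)cc(O[Si](C)(C)C)c1C=O | intermediate
10 | 4-formyl-5-pentyl-3-(trimethylsilyloxy)phenyl 1,5-dimethoxy-3-propylbicyclo[2.2.2]octa-2,5-diene-2-carboxylate (racemic; not isolated) | CCCCCc1cc(OC(=O)C2=C(CCC)C3CCC2(OC)C=C3OC)cc(O[Si](C)(C)C)c1C=O | intermediate
11 | 4-formyl-5-pentyl-3-(trimethylsilyloxy)phenyl 2,4-dimethoxy-6-propylbenzoate (not isolated) | CCCCCc1cc(OC(=O)c2c(CCC)cc(OC)cc2OC)cc(O[Si](C)(C)C)c1C=O | intermediate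
12 | 4-formyl-3-hydroxy-5-pentylphenyl 2,4-dimethoxy-6-propylbenzoate | CCCCCc1cc(OC(=O)c2c(CCC)cc(OC)cc2OC)cc(O)c1C=O | intermediate
13 | 4-[(2,4-dimethoxy-6-propylbenzoyl)oxy]-2-hydroxy-6-pentylbenzoic acid (achiral) | CCCCCc1cc(OC(=O)c2c(CCC)cc(OC)cc2OC)cc(O)c1C(=O)O | target

Total step count: 5
Longest linear sequence: 4 steps (3 to 5 to 8 to 12 to 13); step 1 is a one-step side branch that feeds step 4.

Steps most likely to fail:

Step 4. The cycloaddition to the β-alkyl ynoate may be slower than the thermal decay of diene 2 (hydrogen shifts, loss of methanol), or the loss of ethylene may demand a temperature at which the formyl group or the aryl ester begins to react. The fallback would make ring A on its own and join it by acylation; it sets out from 5. 1,3-Dimethoxy-5-propylbenzene (taken as commercial) would be formylated with POCl3/DMF through (2,4-dimethoxy-6-propylbenzylidene)dimethyliminium chloride F1 to 2,4-dimethoxy-6-propylbenzaldehyde F2, which NaClO2/H2NSO3H would oxidise to 2,4-dimethoxy-6-propylbenzoic acid F3. Trifluoroacetic anhydride in toluene would convert it into 2,4-dimethoxy-6-propylbenzoic trifluoroacetic anhydride F4, which would acylate the non-chelated 4-OH of 5 and so come back to the route at 12.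

Step 5. Hypochlorous acid that escapes the scavenger may chlorinate the electron-rich ring A, whose C3' lies between two methoxy groups. The fallback would move the oxidation ahead of the benzannulation, to a stage at which ring A does not yet exist; it sets out from 8. NaClO2/H2NSO3H would give 4-(hex-2-ynoyloxy)-2-hydroxy-6-pentylbenzoic acid F5, and N,O-bis(trimethylsilyl)acetamide (2.5 equiv) would silylate both acidic groups to trimethylsilyl 4-(hex-2-ynoyloxy)-6-pentyl-2-(trimethylsilyloxy)benzoate F6. Heating with 2 as in step 4 would give 5-pentyl-3-(trimethylsilyloxy)-4-[(trimethylsilyloxy)carbonyl]phenyl 1,5-dimethoxy-3-propylbicyclo[2.2.2]octa-2,5-diene-2-carboxylate F7 and, after loss of ethylene, trimethylsilyl 4-[(2,4-dimethoxy-6-propylbenzoyl)oxy]-6-pentyl-2-(trimethylsilyloxy)benzoate F8. Dilute acid would free both groups, so that the fallback comes back to the route at 13.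

Step 1. The base-mediated double-bond shift may stop at an unfavourable equilibrium, or methanol may be lost with aromatisation during isomerisation and distillation, so that too little conjugated diene reaches step 4. The fallback would make a conjugated diene by enolate silylation instead of isomerisation, at the price of one O-methylation; it sets out from 8, used as its trimethylsilyl ether 9. Commercial 3-methoxycyclohex-2-en-1-one, LiN(i-Pr)2 and Me3SiCl (THF, −78 °C) would give 1-methoxy-3-(trimethylsilyloxy)cyclohexa-1,3-diene F9 by kinetic deprotonation at C6. Under the conditions of step 4 it would add to 9 with the same orientation to give 4-formyl-5-pentyl-3-(trimethylsilyloxy)phenyl 1-methoxy-3-propyl-5-(trimethylsilyloxy)bicyclo[2.2.2]octa-2,5-diene-2-carboxylate F10, which would lose ethylene to 4-formyl-5-pentyl-3-(trimethylsilyloxy)phenyl 2-methoxy-6-propyl-4-(trimethylsilyloxy)benzoate F11. Dilute acid would give 4-formyl-3-hydroxy-5-pentylphenyl 4-hydroxy-2-methoxy-6-propylbenzoate F12. MeI (1.1 equiv) and K2CO3 in acetone would then methylate only the non-chelated 4'-OH, the 2-OH of ring B being held by the formyl group, and so come back to the route at 12.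

## Further compounds
F1 | step 4 | (2,4-dimethoxy-6-propylbenzylidene)dimethyliminium chloride | CCCc1cc(OC)cc(OC)c1C=[N+](C)C.[Cl-]
F2 | step 4 | 2,4-dimethoxy-6-propylbenzaldehyde | CCCc1cc(OC)cc(OC)c1C=O
F3 | step 4 | 2,4-dimethoxy-6-propylbenzoic acid | CCCc1cc(OC)cc(OC)c1C(=O)O
F4 | step 4 | 2,4-dimethoxy-6-propylbenzoic trifluoroacetic anhydride | CCCc1cc(OC)cc(OC)c1C(=O)OC(=O)C(F)(F)F
F5 | step 5 | 4-(hex-2-ynoyloxy)-2-hydroxy-6-pentylbenzoic acid | CCCCCc1cc(OC(=O)C#CCCC)cc(O)c1C(=O)O
F6 | step 5 | trimethylsilyl 4-(hex-2-ynoyloxy)-6-pentyl-2-(trimethylsilyloxy)benzoate | CCCCCc1cc(OC(=O)C#CCCC)cc(O[Si](C)(C)C)c1C(=O)O[Si](C)(C)C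
F7 | step 5 | 5-pentyl-3-(trimethylsilyloxy)-4-[(trimethylsilyloxy)carbonyl]phenyl 1,5-dimethoxy-3-propylbicyclo[2.2.2]octa-2,5-diene-2-carboxylate (racemic) | CCCCCc1cc(OC(=O)C2=C(CCC)C3CCC2(OC)C=C3OC)cc(O[Si](C)(C)C)c1C(=O)O[Si](C)(C)C
F8 | step 5 | trimethylsilyl 4-[(2,4-dimethoxy-6-propylbenzoyl)oxy]-6-pentyl-2-(trimethylsilyloxy)benzoate | CCCCCc1cc(OC(=O)c2c(CCC)cc(OC)cc2OC)cc(O[Si](C)(C)C)c1C(=O)O[Si](C)(C)C
F9 | step 1 | 1-methoxy-3-(trimethylsilyloxy)cyclohexa-1,3-diene | COC1=CC(O[Si](C)(C)C)=CCC1
F10 | step 1 | 4-formyl-5-pentyl-3-(trimethylsilyloxy)phenyl 1-methoxy-3-propyl-5-(trimethylsilyloxy)bicyclo[2.2.2]octa-2,5-diene-2-carboxylate (racemic) | CCCCCc1cc(OC(=O)C2=C(CCC)C3CCC2(OC)C=C3O[Si](C)(C)C)cc(O[Si](C)(C)C)c1C=O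
F11 | step 1 | 4-formyl-5-pentyl-3-(trimethylsilyloxy)phenyl 2-methoxy-6-propyl-4-(trimethylsilyloxy)benzoate | CCCCCc1cc(OC(=O)c2c(CCC)cc(O[Si](C)(C)C)cc2OC)cc(O[Si](C)(C)C)c1C=O
F12 | step 1 | 4-formyl-3-hydroxy-5-pentylphenyl 4-hydroxy-2-methoxy-6-propylbenzoate | CCCCCc1cc(OC(=O)c2c(CCC)cc(O)cc2OC)cc(O)c1C=O
A1 | direct plan | 2,4-dimethoxy-6-propylbenzoic acid | CCCc1cc(OC)cc(OC)c1C(=O)O
A2 | direct plan | benzyl 2,4-dihydroxy-6-pentylbenzoate | CCCCCc1cc(O)cc(O)c1C(=O)OCc1ccccc1
A3 | direct plan | benzyl 4-[(2,4-dimethoxy-6-propylbenzoyl)oxy]-2-hydroxy-6-pentylbenzoate | CCCCCc1cc(OC(=O)c2c(CCC)cc(OC)cc2OC)cc(O)c1C(=O)OCc1ccccc1
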